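**Plan**

- Feature: in the cyclopentenone ring C5–C9, the ester-bearing C6 lies between spiro C5 and vinylic C7. Returned between C6 and C7, the ester carbon completes a six-membered, fully oxygenated carbocycle (an oxidised benzene ring), and a diazo group on C6 next to that carbonyl is the Wolff retron.
- Cuts, in retrosynthetic order: aryl O–Si; C6–OH; C6–C7 (ester carbon back in the ring, giving the six-membered α-diazo enedione); C=N2; the enol ether masking the ring ketone; O1–C5 (spiro ether back to a phenol and a diketone enol); C2–C3 (Claisen); aryl–acetyl and aryl–OH.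
- Forward: the benzene ring of 2,3,4-trimethoxybenzaldehyde becomes the carbocycle; the aroylacetyl chain is joined by Claisen condensation; the furanone ring closes first, by oxidative O-attack on the arene carbon that becomes C5; the six-membered ring is then contracted to the cyclopentenone; C6–OH and desilylation finish.
- Stereochemistry: C5 is set by a chiral iodoarene catalyst in the dearomatising spirocyclisation (step 5). C6 is set from C5 in step 9, the planar extended enolate taking up oxygen on the O1 face.

Key step: step 8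

Assumption: the sense of induction of the chiral iodoarene on diketone 9 cannot be assigned in advance. The (R,R)-catalyst is written; its (S,S)-antipode, made the same way from the other lactate, replaces it if the first run gives the 5R spirocycle.

Numbering: six-membered-ring compounds are numbered O1, C2 (aryl), C3, C4 (C=O), C5 (spiro), C6 (C=O), C7, C8, C9, C10. On contraction, old C10 becomes new C6, old C8 becomes C7, old C7 becomes C8, old C6 becomes C9, and old C9 becomes the ester carbon.

**Step 1**
Reactants: 1 2,3,4-trimethoxybenzaldehyde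
Product: 3 2,3,4-trimethoxyphenol, via 2,3,4-trimethoxyphenyl formate 2 (not isolated)
Conditions: mCPBA, CH2Cl2, 0 °C → rt; then 3 M aq. HCl (cat.), THF, rt
Reagents that add atoms: 3-chloroperoxybenzoic acid (mCPBA), O=C(OO)c1cccc(Cl)c1
Why: Baeyer–Villiger (Dakin-type) oxidation, in which the electron-rich aryl group migrates in the peracid adduct of the aldehyde to give formate 2, which dilute acid hydrolyses while the methyl ethers stay inert.

**Step 2**
Reactants: 3 2,3,4-trimethoxyphenol; 4 acetyl chloride
Product: 6 1-(2-hydroxy-3,4,5-trimethoxyphenyl)ethan-1-one, via 2,3,4-trimethoxyphenyl acetate 5 (not isolated)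
Conditions: AcCl (1.2 equiv), Sc(OTf)3 (10 mol %), toluene–MeNO2, 100 °C
Reagents that add atoms: acetyl chloride (4), CC(Cl)=O
Why: O-acetylation followed by metal-triflate-catalysed Fries rearrangement should place the acetyl group on C6 of the phenol (ortho to OH, para to the 3-methoxy group), and the chelated o-hydroxy ketone resists further acylation.

**Step 3**
Reactants: 7 methyl 4-hydroxybenzoate
Product: 8 methyl 4-[(triisopropylsilyl)oxy]benzoate
Conditions: TIPSCl, imidazole, DMF, rt
Reagents that add atoms: triisopropylsilyl chloride, CC(C)[Si](Cl)(C(C)C)C(C)C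
Why: Standard imidazole-mediated silylation of a phenol; the TIPS ether is chosen because it should survive lithium methoxide, peracid, dilute acid, amide bases and photolysis, and it keeps this ring out of the later phenol oxidation.

**Step 4**
Reactants: 6 1-(2-hydroxy-3,4,5-trimethoxyphenyl)ethan-1-one; 8 methyl 4-[(triisopropylsilyl)oxy]benzoate
Product: 9 1-(2-hydroxy-3,4,5-trimethoxyphenyl)-3-{4-[(triisopropylsilyl)oxy]phenyl}propane-1,3-dione (enolised in solution)
Conditions: LiHMDS (3.5 equiv), THF, −78 °C → rt; 1 M HCl to pH 5 at 0 °C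
Reagents that add atoms: none
Why: Crossed Claisen condensation of the phenoxide/enolate dianion of 6 with the non-enolisable ester 8, driven by deprotonation of the product diketone; the cold, weakly acidic quench avoids cyclodehydration to the flavone.

**Step 5**
Reactants: 9 1-(2-hydroxy-3,4,5-trimethoxyphenyl)-3-{4-[(triisopropylsilyl)oxy]phenyl}propane-1,3-dione
Product: 10 (5S)-7,8,9-trimethoxy-2-{4-[(triisopropylsilyl)oxy]phenyl}-1-oxaspiro[4.5]deca-2,7,9-triene-4,6-dione
Conditions: (R,R)-2-iodo-1,3-bis[1-(mesitylcarbamoyl)ethoxy]benzene (10 mol %), mCPBA (1.2 equiv, slow addition), CH2Cl2 with (CF3)2CHOH as additive, −20 °C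
Reagents that add atoms: none
Why: Proposed new method: the phenol OH of 9 exchanges onto the chiral aryl-λ3-iodane formed in situ from the iodoarene and mCPBA, and the diketone enol oxygen, held cis to the arene by the enol double bond, attacks the acyl-bearing ortho carbon 5-exo-trig as the iodoarene leaves, the lactamide arms differentiating the two arene faces and so setting C5. The closest known reaction types are the chiral-iodoarene-catalysed oxidative ortho-spirolactonisation and spiroetherification of phenols and naphthols, and the oxidative O-attack at an acyl-bearing ring carbon that gives grisan-type spirodienones.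

**Step 6**
Reactants: 10 (5S)-7,8,9-trimethoxy-2-{4-[(triisopropylsilyl)oxy]phenyl}-1-oxaspiro[4.5]deca-2,7,9-triene-4,6-dione
Product: 11 (5S)-7,8-dimethoxy-2-{4-[(triisopropylsilyl)oxy]phenyl}-1-oxaspiro[4.5]deca-2,7-diene-4,6,9-trione
Conditions: 0.5 M aq. HCl, THF, 0 °C, short reaction time; used directly
Reagents that add atoms: water, O
Why: Acid-catalysed enol-ether hydrolysis: C10 is the terminus of a dienol ether pushed by the 9- and 7-methoxy groups, so protonation there and addition of water at C9 with loss of methanol should give the cross-conjugated enedione faster than the vinylogous-ester methoxy groups at C7/C8 or the furanone react, and C5 is not involved.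

**Step 7**
Reactants: 11 (5S)-7,8-dimethoxy-2-{4-[(triisopropylsilyl)oxy]phenyl}-1-oxaspiro[4.5]deca-2,7-diene-4,6,9-trione
Product: 13 (5S)-10-diazo-7,8-dimethoxy-2-{4-[(triisopropylsilyl)oxy]phenyl}-1-oxaspiro[4.5]deca-2,7-diene-4,6,9-trione, via 10-trifluoroacetyl trione 12 (not isolated)
Conditions: LiHMDS (1.1 equiv), THF, −78 °C; CF3CO2CH2CF3, −78 °C, 10 min; cold 5 % HCl wash, crude 12 taken on; MsN3, Et3N, MeCN, rt, dark
Reagents that add atoms: methanesulfonyl azide, CS(=O)(=O)N=[N+]=[N-]; 2,2,2-trifluoroethyl trifluoroacetate, O=C(OCC(F)(F)F)C(F)(F)F (its trifluoroacetyl group stays only in intermediate 12)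
Why: Detrifluoroacetylative (deacylative Regitz) diazo transfer: the kinetic lithium enolate at the only enolisable position C10 is acylated within minutes at −78 °C, where β-elimination of the spiro-ether oxygen should be slow as it is for flavanone enolates, and the activated dicarbonyl then takes up N2 from the sulfonyl azide with loss of the trifluoroacetyl group.

**Step 8**
Reactants: 13 (5S)-10-diazo-7,8-dimethoxy-2-{4-[(triisopropylsilyl)oxy]phenyl}-1-oxaspiro[4.5]deca-2,7-diene-4,6,9-trione; 14 methanol
Product: 16 methyl (5S)-7,8-dimethoxy-4,9-dioxo-2-{4-[(triisopropylsilyl)oxy]phenyl}-1-oxaspiro[4.4]nona-2,7-diene-6-carboxylate (C6 epimer mixture), via spiro ketene 15 (not isolated)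
Conditions: hν (365 nm LED, Pyrex), degassed MeOH (0.01 M), 0–10 °C
Reagents that add atoms: methanol (14), CO
Why: Direct irradiation of the s-cis-locked cyclic α-diazo ketone expels N2 with concerted 1,2-shift of vinylic C8 (the future C7) from the C9 carbonyl to the diazo carbon C10 (the future C6); the former carbonyl carbon leaves the ring as ketene 15, which methanol traps as the methyl ester after ketonisation of the ester enol. This is the photochemical Wolff ring contraction of cyclic α-diazo ketones in an alcohol, with the vinyl migration known from α′-diazo enones that give vinylketenes. The cyclopentenone ring is closed by this 1,2-shift inside the six-membered ring, a ring contraction with no exo/endo cyclisation involved, and the furanone ring is a spectator. C6 becomes a stereocentre that is not controlled, since it is an acidic CH whose epimers (and the C8–H tautomer) all converge in step 9; C5 is not touched. The step needs chemoselectivity only: Wolff shift against O–H insertion of a free carbene into methanol, against 1,2-shifts from C5 and against photoreactions of the aryl furanone. The fixed s-cis geometry, the absence of a sensitiser, long-wavelength light absorbed by the diazo chromophore and dilute oxygen-free methanol should secure it.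

**Step 9**
Reactants: 16 methyl (5S)-7,8-dimethoxy-4,9-dioxo-2-{4-[(triisopropylsilyl)oxy]phenyl}-1-oxaspiro[4.4]nona-2,7-diene-6-carboxylate
Product: 17 methyl (5S,6R)-6-hydroxy-7,8-dimethoxy-4,9-dioxo-2-{4-[(triisopropylsilyl)oxy]phenyl}-1-oxaspiro[4.4]nona-2,7-diene-6-carboxylate
Conditions: (±)-trans-2-(phenylsulfonyl)-3-phenyloxaziridine (1.2 equiv), K2CO3 (0.2 equiv), 18-crown-6 (0.2 equiv), toluene, −20 °C; AcOH quench
Reagents that add atoms: trans-2-(phenylsulfonyl)-3-phenyloxaziridine, O=S(=O)(c1ccccc1)N2OC2c3ccccc3
Why: Electrophilic hydroxylation of a stabilised enolate by an N-sulfonyloxaziridine under substoichiometric base: all forms of 16 give one extended enolate, which should take up oxygen at C6 (C8 carries a methoxy group and the stronger ketone acceptor) on the face of ring oxygen O1, anti to the bulkier C4 carbonyl of the orthogonal furanone, giving 6R, while the alkoxide is protonated at once by the next molecule of 16 so that retro-aldol opening of C5–C6 is avoided.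

**Step 10**
Reactants: 17 methyl (5S,6R)-6-hydroxy-7,8-dimethoxy-4,9-dioxo-2-{4-[(triisopropylsilyl)oxy]phenyl}-1-oxaspiro[4.4]nona-2,7-diene-6-carboxylate
Product: 18 target
Conditions: TBAF (1.2 equiv), AcOH (1.5 equiv), THF, 0 °C
Reagents that add atoms: none
Why: Fluoride cleavage of the aryl silyl ether, buffered with acetic acid so that no tertiary alkoxide is exposed to retro-aldol chemistry; no stereocentre is touched.

**Compound list**

1 | 2,3,4-trimethoxybenzaldehyde | COc1ccc(C=O)c(OC)c1OC | starting material
2 | 2,3,4-trimethoxyphenyl formate | COc1ccc(OC=O)c(OC)c1OC | intermediate (not isolated)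
3 | 2,3,4-trimethoxyphenol | COc1ccc(O)c(OC)c1OC | intermediate
4 | acetyl chloride | CC(Cl)=O | starting material
5 | 2,3,4-trimethoxyphenyl acetate | CC(=O)Oc1ccc(OC)c(OC)c1OC | intermediate (not isolated)
6 | 1-(2-hydroxy-3,4,5-trimethoxyphenyl)ethan-1-one | CC(=O)c1cc(OC)c(OC)c(OC)c1O | intermediate
7 | methyl 4-hydroxybenzoate | COC(=O)c1ccc(O)cc1 | starting material
8 | methyl 4-[(triisopropylsilyl)oxy]benzoate | COC(=O)c1ccc(O[Si](C(C)C)(C(C)C)C(C)C)cc1 | intermediate
9 | 1-(2-hydroxy-3,4,5-trimethoxyphenyl)-3-{4-[(triisopropylsilyl)oxy]phenyl}propane-1,3-dione | COc1cc(C(=O)CC(=O)c2ccc(O[Si](C(C)C)(C(C)C)C(C)C)cc2)c(O)c(OC)c1OC | intermediate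
10 | (5S)-7,8,9-trimethoxy-2-{4-[(triisopropylsilyl)oxy]phenyl}-1-oxaspiro[4.5]deca-2,7,9-triene-4,6-dione | C1=C(OC)C(OC)=C(OC)C(=O)[C@]12OC(c3ccc(O[Si](C(C)C)(C(C)C)C(C)C)cc3)=CC2=O | intermediate
11 | (5S)-7,8-dimethoxy-2-{4-[(triisopropylsilyl)oxy]phenyl}-1-oxaspiro[4.5]deca-2,7-diene-4,6,9-trione | C1C(=O)C(OC)=C(OC)C(=O)[C@]12OC(c3ccc(O[Si](C(C)C)(C(C)C)C(C)C)cc3)=CC2=O | intermediate
12 | (5S)-7,8-dimethoxy-10-(trifluoroacetyl)-2-{4-[(triisopropylsilyl)oxy]phenyl}-1-oxaspiro[4.5]deca-2,7-diene-4,6,9-trione (C10 undefined, largely enolised) | FC(F)(F)C(=O)C1C(=O)C(OC)=C(OC)C(=O)[C@]12OC(c3ccc(O[Si](C(C)C)(C(C)C)C(C)C)cc3)=CC2=O | intermediate (not isolated)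
13 | (5S)-10-diazo-7,8-dimethoxy-2-{4-[(triisopropylsilyl)oxy]phenyl}-1-oxaspiro[4.5]deca-2,7-diene-4,6,9-trione | [N-]=[N+]=C1C(=O)C(OC)=C(OC)C(=O)[C@]12OC(c3ccc(O[Si](C(C)C)(C(C)C)C(C)C)cc3)=CC2=O | intermediate
14 | methanol | CO | starting material
15 | (5S)-7,8-dimethoxy-6-(oxomethylidene)-2-{4-[(triisopropylsilyl)oxy]phenyl}-1-oxaspiro[4.4]nona-2,7-diene-4,9-dione | O=C=C1C(OC)=C(OC)C(=O)[C@]12OC(c3ccc(O[Si](C(C)C)(C(C)C)C(C)C)cc3)=CC2=O | intermediate (not isolated)
16 | methyl (5S)-7,8-dimethoxy-4,9-dioxo-2-{4-[(triisopropylsilyl)oxy]phenyl}-1-oxaspiro[4.4]nona-2,7-diene-6-carboxylate (C6 epimer mixture) | COC(=O)C1C(OC)=C(OC)C(=O)[C@]12OC(c3ccc(O[Si](C(C)C)(C(C)C)C(C)C)cc3)=CC2=O | intermediate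
17 | methyl (5S,6R)-6-hydroxy-7,8-dimethoxy-4,9-dioxo-2-{4-[(triisopropylsilyl)oxy]phenyl}-1-oxaspiro[4.4]nona-2,7-diene-6-carboxylate (6-OH cis to O1) | COC(=O)[C@@]1(O)C(OC)=C(OC)C(=O)[C@]12OC(c3ccc(O[Si](C(C)C)(C(C)C)C(C)C)cc3)=CC2=O | intermediate
18 | methyl (5S,6R)-6-hydroxy-2-(4-hydroxyphenyl)-7,8-dimethoxy-4,9-dioxo-1-oxaspiro[4.4]nona-2,7-diene-6-carboxylate | COC(=O)[C@@]1(O)C(OC)=C(OC)C(=O)[C@]12OC(c3ccc(O)cc3)=CC2=O | target

**Step count and risks**

Total step count: 10. Longest linear sequence: 9 (steps 1, 2 and 4–10 from 2,3,4-trimethoxybenzaldehyde).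

Step 5 is the least secure. Three things may go wrong. An external nucleophile may attack the methoxy-bearing carbon para to the phenol oxygen, which ends in oxidative demethylation to a quinone. The peracid may over-oxidise the diketone α-carbon or the product dienol ether. The catalyst may transfer chirality poorly to an enol-oxygen nucleophile. The fallback sets out from 9 and closes the ring without a chiral catalyst or peracid, using stoichiometric PhI(OAc)2 in (CF3)2CHOH at 0 °C. This is the standard λ3-iodane dearomatisation of a phenol by an internal oxygen nucleophile, the reaction type that gives grisan-type spirodienones at an acyl-bearing ring carbon. It should give racemic 7,8,9-trimethoxy-2-{4-[(triisopropylsilyl)oxy]phenyl}-1-oxaspiro[4.5]deca-2,7,9-triene-4,6-dione F1. Preparative chromatography on a polysaccharide chiral phase then supplies the 5S enantiomer, and the route is rejoined at 10.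

Step 7 is next. The C10 enolate of 11 carries the spiro-ether oxygen in the β-position, so E1cB ring opening to an acylquinone may compete with acylation; that would destroy C5 and lead on to a flavone. The fallback sets out from 10 and never forms this enolate. The intact enol ether is C-trifluoroacetylated at its nucleophilic terminus C10 with trifluoroacetic anhydride and pyridine in CH2Cl2 at 0 °C, the known acylation of enol ethers to β-alkoxyvinyl trifluoromethyl ketones. This should give (5S)-7,8,9-trimethoxy-10-(trifluoroacetyl)-2-{4-[(triisopropylsilyl)oxy]phenyl}-1-oxaspiro[4.5]deca-2,7,9-triene-4,6-dione F2. Dilute aqueous acid hydrolyses its now doubly activated 9-methoxy group to the trifluoroacetyl trione 12. Methanesulfonyl azide and triethylamine then give the diazo compound, and the route is rejoined at 13.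

Step 9 is third. The extended enolate may be oxygenated at C8 instead of C6, oxygen may arrive on the face of the C4 carbonyl, or a long-lived alkoxide may open C5–C6 by retro-aldol and scramble C5. The fallback sets out from 16 and replaces the enolate with a neutral silyl dienol ether. Soft enolisation with TMSOTf and Et3N in CH2Cl2 at −78 °C should give methyl (5R by CIP priority only, same spatial arrangement)-7,8-dimethoxy-4-oxo-2-{4-[(triisopropylsilyl)oxy]phenyl}-9-[(trimethylsilyl)oxy]-1-oxaspiro[4.4]nona-2,6,8-triene-6-carboxylate F3. Dimethyldioxirane in acetone at −78 °C (vinylogous Rubottom oxidation, attack at the diene terminus as with steroidal 3,5-dienol ethers) is expected to deliver oxygen to C6 with silyl transfer, giving methyl (5S,6R)-7,8-dimethoxy-4,9-dioxo-2-{4-[(triisopropylsilyl)oxy]phenyl}-6-[(trimethylsilyl)oxy]-1-oxaspiro[4.4]nona-2,7-diene-6-carboxylate F4. No alkoxide is formed at any point. Citric acid in methanol removes the trimethylsilyl group, and the route is rejoined at 17.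

**Further compounds**

F1 | step 5 | racemic 7,8,9-trimethoxy-2-{4-[(triisopropylsilyl)oxy]phenyl}-1-oxaspiro[4.5]deca-2,7,9-triene-4,6-dione | C1=C(OC)C(OC)=C(OC)C(=O)C12OC(c3ccc(O[Si](C(C)C)(C(C)C)C(C)C)cc3)=CC2=O
F2 | step 7 | (5S)-7,8,9-trimethoxy-10-(trifluoroacetyl)-2-{4-[(triisopropylsilyl)oxy]phenyl}-1-oxaspiro[4.5]deca-2,7,9-triene-4,6-dione | O=C(C1=C(OC)C(OC)=C(OC)C(=O)[C@]12OC(c3ccc(O[Si](C(C)C)(C(C)C)C(C)C)cc3)=CC2=O)C(F)(F)F
F3 | step 9 | methyl (5R)-7,8-dimethoxy-4-oxo-2-{4-[(triisopropylsilyl)oxy]phenyl}-9-[(trimethylsilyl)oxy]-1-oxaspiro[4.4]nona-2,6,8-triene-6-carboxylate | COC(=O)C1=C(OC)C(OC)=C(O[Si](C)(C)C)[C@]12OC(c3ccc(O[Si](C(C)C)(C(C)C)C(C)C)cc3)=CC2=O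
F4 | step 9 | methyl (5S,6R)-7,8-dimethoxy-4,9-dioxo-2-{4-[(triisopropylsilyl)oxy]phenyl}-6-[(trimethylsilyl)oxy]-1-oxaspiro[4.4]nona-2,7-diene-6-carboxylate | COC(=O)[C@@]1(O[Si](C)(C)C)C(OC)=C(OC)C(=O)[C@]12OC(c3ccc(O[Si](C(C)C)(C(C)C)C(C)C)cc3)=CC2=O
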